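(The earlier runs and the new flask are simulated on assumed constants, noise included.)

Start from the slowness of the coupling: these flasks take days, so reckon the pace first.

| setting | autumn | dawn | summer | flask |
|---|---|---|---|---|
| left-handed substrate | 0.40 M | 0.40 M | 0.40 M | 0.40 M |
| right-handed substrate | 0.40 M | 0.40 M | 0.40 M | 0.40 M |
| coupling partner | 0.50 M | 2 M | 1 M | 1.00 M |
| free catalyst | 0.28 mM | 0.28 mM | 0.28 mM | 0.28 mM |
| racemization catalyst | 0.52 mM | 0.52 mM | 1 mM | 0.52 mM |
| remark | run made earlier | run made earlier | run made earlier |  |
| time |  |  |  | 10 d |

| run | time / d | left-handed substrate / % | right-handed substrate / % |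
|---|---|---|---|
| autumn | 0.625 | 47 | 46 |
| autumn | 1.67 | 44 | 48 |
| autumn | 3.00 | 39 | 40 |
| autumn | 5.00 | 38 | 37 |
| autumn | 8.00 | 35 | 35 |
| autumn | 10.0 | 32 | 32 |
| autumn | 12.0 | 28 | 32 |
| dawn | 1.67 | 29 | 34 |
| dawn | 3.00 | 20 | 22 |
| dawn | 5.00 | 15 | 14 |
| dawn | 6.00 | 9 | 11 |
| dawn | 8.00 | 5 | 8 |
| dawn | 10.0 | 5 | 1 |
| dawn | 12.0 | 3 | 6 |
| summer | 2.50 | 39 | 36 |
| summer | 5.00 | 25 | 28 |
| summer | 8.00 | 22 | 18 |
| summer | 10.0 | 18 | 18 |
| summer | 12.0 | 17 | 14 |

(readings scatter by 2 percentage points)

- free catalyst is single-handed; left-handed substrate and right-handed substrate are mirror images of each other, charged as a racemate, each of them at the stated concentration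
- the numbers in the tables scatter with a standard deviation of 2 percentage points
- steps under discussion: left-handed product <-> right-handed product; coupling partner + free catalyst + right-handed substrate -> free catalyst + right-handed product; coupling partner -> decomposition product; left-handed substrate + racemization catalyst <-> right-handed substrate + racemization catalyst; coupling partner + free catalyst + left-handed substrate -> free catalyst + left-handed product; 2 racemization catalyst <-> resting dimer
- an excess is the difference of the two amounts in percent of their sum
- an excess is below zero if the other one leads

- part of the left-handed substrate and right-handed substrate charged together that has reacted at 10 d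
- excess of left-handed product over right-handed product in the product at 10 d
- excess of right-handed substrate over left-handed substrate among what is left of the two at 10 d

Take the main step first: coupling at rate k·S·B, with S both substrates together and B the coupling partner. Integrate it through the summer reading at 10.0 d, where a fraction f = 36.0% of S is left. This gives k = 0.152 L mol⁻¹ d⁻¹. Dawn, with 0.52 mM of racemization catalyst and twice summer's partner, reads 0.151 L mol⁻¹ d⁻¹ at 5.00 d. The law therefore carries over, and my c for the flask is 64.0%.

Add substrate racemization. The two substrates read level within their scatter, so take eS near zero and leave c where it stands.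

Add product racemization. The readings hold no product, so commit to no eP. Reckon instead the renewal rate ρ, the product made per day per product present: ρ = k·S·B over product, which is 0.0418 d⁻¹ for the flask at 10 d. Excess enters with fresh product and leaves by relaxation, so reckon eP from their balance: eP = F·ρ/(ρ+λ), with F the excess of fresh product and λ the relaxation rate. The crossing in this balance is λ = ρ: with λ below ρ, eP stands nearer F; with λ above ρ, nearer zero. The readings give neither F nor λ.

The forecast gives c 64%, eP 50% and eS 1%, and calls eP “a guess assuming a usefully selective catalyst”.

The flask gives c 64.8%, eP 2.79% and eS 0.0889%.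

    left-handed product ⇌ right-handed product (k = 0.0150 h⁻¹)
    coupling partner + free catalyst + right-handed substrate → free catalyst + right-handed product (k = 14.0 L² mol⁻² h⁻¹)
    coupling partner → decomposition product (k = 5.30 × 10⁻⁵ h⁻¹)
    left-handed substrate + racemization catalyst ⇌ right-handed substrate + racemization catalyst, rate k4*[racemization catalyst]*[left-handed substrate] forward; the back reaction follows from the equilibrium constant (k = 2900 L mol⁻¹ h⁻¹)
    coupling partner + free catalyst + left-handed substrate → free catalyst + left-handed product (k = 33.0 L² mol⁻² h⁻¹)
    2 racemization catalyst ⇌ resting dimer, settled at all times (K = 2300 L mol⁻¹)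

The forecast and the flask part on eP, by 47 percentage points. Product relaxes with half-life 0.963 d, so λ = 0.720 d⁻¹, far above ρ. With selectivity factor 2.36, F = 40.4%, and the balance gives 2.22%, lower than the flask's 2.79%. In the neighbour with 1.7 × 10⁻⁴ M of free catalyst, scale k to 0.0923 L mol⁻¹ d⁻¹. Then S keeps a fraction 49.6%, so c is 50.4%, against 51.2% simulated. Its ρ is 0.0544 d⁻¹, so the balance gives 2.84%, and that neighbour's eP is 3.47%.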